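**Plan**

1. Retrosynthetic cuts: the C10–O ester bond (acid 27), C11–C12 (CO insertion), C4–CH3, the C5–O, C8–O and C10–O bonds, then C6–C7 with re-closure of C4–C9 (retro oxy-Cope), C4–C5 (vinyl addition), and the Diels–Alder bonds C1–C2 and C9–C10 together with the ketal C3–O bonds.
2. Enabling feature: ring A (C1, C2, C7, C8, C9, C10) carries the cis C2–C7 fusion with C8 beside it, so one extra C4–C9 bond turns it into a bicyclo[2.2.2]octene whose C4 carbinol bears the C5=C6 vinyl group, giving the 3-oxy-1,5-diene C6=C5–C4–C9–C8=C7.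
3. Forward order: guaiacol dearomatisation and intramolecular Diels–Alder reaction build the bicycle (ring A atoms plus C3 and C4); vinyl addition and the anionic oxy-Cope shift close ring B; then ring B is finished (C5–O, C4–CH3), ring A is oxygenated (C10, C8), the C10 ester is attached and C11 is turned into the acrylic acid.
4. Stereochemistry: the absolute configuration comes from (S)-but-3-en-2-ol, which also supplies C11 and C13 and whose centre is later oxidised away; C1 and C2 come from the tether, C7 from the suprafacial shift, C5 and C8 from convex-face attack on the cis-decalin, C10 from hydroxyl-directed hydride delivery; the ester alkene geometry is locked in a dioxepine ring.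

Key step: step 5

Numbering used throughout: C1–C13 as in the target (C1 carries C11; C2 and C7 are the fusion carbons; ring B is C2–C7; C12 is the carboxyl carbon, C13 the methylene carbon). In the decalins β is the face of H2 and H7. In the bicyclic compounds the three bridges between bridgeheads C2 and C9 are named by their atoms.

Remark: the ketal centre of 3 is assumed to form without facial preference, so 4 is expected together with one diastereomer (mirror-image bicycle, same carbinol centre), which is removed by chromatography.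

**Route**

Step 1
Reactants: 1 2-methoxy-5-methylphenol; 2 (S)-but-3-en-2-ol
Product: 4 tricyclic keto ketal, via masked o-benzoquinone 3 (not isolated)
Conditions: PhI(OAc)2, 2 (3 equiv), CH2Cl2, 0 → 40 °C, slow addition of 1; chromatography
Reagents that add atoms: none
Why: Oxidative dearomatisation by the trivalent iodine reagent in the presence of 2 should give the mixed-ketal dienone 3, whose tethered alkene adds in an intramolecular Diels–Alder reaction on the only diene face it can reach, so C11 ends syn to the C3–C4 bridge and C1, C2 and C9 follow from the ketal centre.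

Step 2
Reactants: 4 tricyclic keto ketal
Product: 5 hydroxy ketone
Conditions: SmI2 (5 equiv), THF/MeOH, −78 °C → rt
Reagents that add atoms: none
Why: SmI2 reduction of an α-alkoxy ketone should cleave both α C–O bonds in turn (ketyl, then samarium enolate, then protonation), removing the methoxy group and opening the oxolane to leave C3 as CH2 and the (S)-alcohol on C11 without touching a stereocentre.

Step 3
Reactants: 5 hydroxy ketone
Product: 6 silyl ether ketone
Conditions: TBSCl, imidazole, DMF, 40 °C
Reagents that add atoms: tert-butylchlorodimethylsilane CC(C)(C)[Si](C)(C)Cl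
Why: Imidazole-promoted silylation of the secondary alcohol is standard and leaves the ketone untouched.

Step 4
Reactants: 6 silyl ether ketone; 7 vinylmagnesium bromide
Product: 8 tertiary vinyl carbinol
Conditions: THF, −78 → 0 °C; aq. NH4Cl
Reagents that add atoms: none
Why: Grignard 1,2-addition should occur on the ketone face next to the C7=C8 bridge, because the other face is blocked by the C1–C10 bridge and the C11 substituent on it, which sets C4 with vinyl syn to the alkene bridge.

Step 5
Reactants: 8 tertiary vinyl carbinol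
Product: 11 triethylsilyl enol ether of the cis-fused bicycle, via potassium alkoxide 9 (not isolated), via potassium enolate 10 (not isolated)
Conditions: KH, 18-crown-6, THF, 0 °C → rt; then Et3SiCl, Et3N, −78 °C
Reagents that add atoms: triethylchlorosilane CC[Si](CC)(CC)Cl; potassium hydride [K+].[H-] (potassium in 9 and 10 only)
Why: KH with 18-crown-6 gives the free potassium alkoxide 9, whose 3-oxido-1,5-diene (C6=C5–C4(O−)–C9–C8=C7) should undergo a concerted [3,3] sigmatropic shift, the closest known reaction type being the anionic oxy-Cope rearrangement of 2-vinylbicyclo[2.2.2]oct-5-en-2-olates to cis-fused octalenones. Ring B (C2–C3–C4–C5–C6–C7) closes by suprafacial C6–C7 bond formation through the boat-like array that the bicycle enforces while the C4–C9 bond breaks, so the bicyclo[2.2.2]octene becomes the bicyclo[4.4.0]decadiene without a free intermediate. C7 is the only new stereocentre and is set by the substrate, since C6 can reach C7 only on the alkene face turned toward the C3–C4 bridge, which places H7 cis to H2. The step needs the vinyl group syn to the C7=C8 bridge, which step 4 provides, and a regiodefined enolate, which cold O-silylation of 10 secures as the C4=C5 enol ether only. The alkoxide acceleration lets the shift run near room temperature, so the C11 silyl ether and the C8=C9 alkene are left alone.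

Step 6
Reactants: 11 triethylsilyl enol ether
Product: 13 5β-triethylsilyloxy C4 ketone, via silyloxy oxirane 12 (not isolated)
Conditions: mCPBA (1.0 equiv), NaHCO3, CH2Cl2, −30 → 0 °C
Reagents that add atoms: 3-chloroperbenzoic acid OOC(=O)c1cccc(Cl)c1
Why: In this Rubottom oxidation the electron-rich enol ether should be epoxidised before the C8=C9 alkene and on the convex β face of ring B (the α face is screened by the axial ring A bond), and oxirane 12 opens with 1,4-silyl shift to the α-silyloxy ketone, setting C5.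

Step 7
Reactants: 13 5β-triethylsilyloxy C4 ketone
Product: 15 C3=C4 enol triflate, via lithium enolate 14 (not isolated)
Conditions: LiN(iPr)2, THF, −78 °C; PhNTf2, −78 → 0 °C
Reagents that add atoms: N-phenylbis(trifluoromethanesulfonimide) FC(F)(F)S(=O)(=O)N(c1ccccc1)S(=O)(=O)C(F)(F)F; lithium diisopropylamide [Li+].CC(C)[N-]C(C)C (lithium in 14 only)
Why: Kinetic deprotonation of an α-silyloxy ketone by a hindered amide base should take place at the C3 methylene and not at the oxygen-bearing C5 methine, and O-sulfonylation of enolate 14 gives the enol triflate (enol triflate formation).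

Step 8
Reactants: 15 C3=C4 enol triflate
Product: 16 4-methyl diene
Conditions: MeMgBr, Fe(acac)3 (5 mol%), THF/NMP, −30 → 0 °C
Reagents that add atoms: methylmagnesium bromide C[Mg]Br
Why: Iron-catalysed Kumada-type cross-coupling of an alkenyl triflate with a Grignard reagent should replace the triflate by methyl without moving the C3=C4 alkene, and silyl ethers are tolerated.

Step 9
Reactants: 16 4-methyl diene
Product: 17 5β-alcohol
Conditions: PPTS (cat.), MeOH/CH2Cl2, 0 °C
Reagents that add atoms: none
Why: Acid-catalysed methanolysis should cleave the secondary triethylsilyl ether well before the hindered tert-butyldimethylsilyl ether (selective desilylation).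

Step 10
Reactants: 17 5β-alcohol
Product: 18 5β-acetate
Conditions: Ac2O, pyridine, DMAP (cat.), CH2Cl2, rt
Reagents that add atoms: acetic anhydride CC(=O)OC(C)=O
Why: DMAP-catalysed acetylation of the secondary allylic alcohol installs the C5 acetate with retention.

Step 11
Reactants: 18 5β-acetate
Product: 19 ring A enone
Conditions: CrO3, 3,5-dimethylpyrazole, CH2Cl2, −20 °C
Reagents that add atoms: chromium trioxide O=[Cr](=O)=O
Why: Allylic C–H oxidation with the CrO3–3,5-dimethylpyrazole complex should convert the C10 methylene next to the CH end of the ring A alkene into the enone, since ring B offers no allylic CH2 (C5 is an acetoxy-deactivated methine, C2 a methine).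

Step 12
Reactants: 19 ring A enone
Product: 21 8β-hydroxy C10 ketone, via tertiary boronate 20 (not isolated)
Conditions: B2pin2, CuCl (10 mol%), NaOtBu (10 mol%), DPEphos (10 mol%), MeOH (2 equiv), THF, rt; then NaBO3·4H2O, THF/H2O, rt
Reagents that add atoms: sodium perborate [Na+].[O-]OB=O; bis(pinacolato)diboron CC1(C)OB(OC1(C)C)B1OC(C)(C)C(C)(C)O1 (boron in 20 only)
Why: Copper-catalysed conjugate borylation of the β,β-disubstituted enone followed by perborate oxidation with retention amounts to a conjugate hydration, and the boryl copper should add to C8 on the convex β face, anti to the axial C2–C3 bond, which sets the tertiary carbinol.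

Step 13
Reactants: 21 8β-hydroxy C10 ketone
Product: 22 8β,10α-diol
Conditions: Me4NBH(OAc)3, MeCN/AcOH, −30 → −20 °C
Reagents that add atoms: none
Why: In this Evans–Saksena reduction the C8 hydroxyl binds boron and delivers hydride to C10 on the β face, which should give the 1,3-anti diol with the C10 hydroxyl α and cis to C11.

Step 14
Reactants: 23 but-2-yne-1,4-diol
Product: 24 (E)-2-(tributylstannyl)but-2-ene-1,4-diol
Conditions: Bu3SnH, PdCl2(PPh3)2 (2 mol%), THF, rt
Reagents that add atoms: tributyltin hydride CCCC[SnH](CCCC)CCCC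
Why: Palladium-catalysed hydrostannation of the symmetric alkyne is a syn addition, so the two CH2OH groups end cis.

Step 15
Reactants: 24 (E)-2-(tributylstannyl)but-2-ene-1,4-diol
Product: 25 stannyl dioxepine
Conditions: 2,2-dimethoxypropane, PPTS (cat.), CH2Cl2, rt
Reagents that add atoms: 2,2-dimethoxypropane COC(C)(C)OC
Why: Acid-catalysed transketalisation closes the seven-membered acetonide, which only the cis diol can form and which locks the alkene geometry.

Step 16
Reactants: 25 stannyl dioxepine
Product: 27 2,2-dimethyl-4,7-dihydro-1,3-dioxepine-5-carboxylic acid, via alkenyllithium 26 (not isolated)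
Conditions: n-BuLi, THF, −78 °C; CO2; cold dilute HCl to pH 4
Reagents that add atoms: carbon dioxide O=C=O; n-butyllithium [Li]CCCC (lithium in 26 only)
Why: Tin–lithium exchange proceeds with retention at the alkenyl carbon and carboxylation of the alkenyllithium gives the acid.

Step 17
Reactants: 22 8β,10α-diol; 27 dioxepine carboxylic acid
Product: 29 C10 ester, via mixed anhydride 28 (not isolated)
Conditions: 2,4,6-trichlorobenzoyl chloride, Et3N, THF, rt; then 22, DMAP, toluene, rt → 40 °C
Reagents that add atoms: 2,4,6-trichlorobenzoyl chloride O=C(Cl)c1c(Cl)cc(Cl)cc1Cl (in 28 only)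
Why: In this Yamaguchi esterification the mixed anhydride should transfer the less hindered acyl group to the secondary C10 hydroxyl under DMAP catalysis, while the tertiary C8 hydroxyl stays free and the ring-locked alkene cannot isomerise.

Step 18
Reactants: 29 C10 ester
Product: 30 C11 alcohol
Conditions: Et3N·3HF, THF, rt → 40 °C
Reagents that add atoms: none
Why: Fluoride cleavage of the Si–O bond under non-basic conditions should free the C11 alcohol without 1,3-acyl migration from C10 and without harm to the acetonide.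

Step 19
Reactants: 30 C11 alcohol
Product: 31 C11 methyl ketone
Conditions: Dess–Martin periodinane, NaHCO3, CH2Cl2, 0 °C → rt
Reagents that add atoms: none
Why: Dess–Martin oxidation under buffered neutral conditions converts the secondary alcohol into the methyl ketone, erasing the auxiliary centre at C11 without enolisation toward C1.

Step 20
Reactants: 31 C11 methyl ketone
Product: 32 C8 trimethylsilyl ether
Conditions: 1-(trimethylsilyl)imidazole, CH2Cl2, rt
Reagents that add atoms: 1-(trimethylsilyl)imidazole C[Si](C)(C)n1ccnc1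
Why: Silylation of the tertiary alcohol with a reagent that does not enolise ketones masks the only acidic O–H before the base step.

Step 21
Reactants: 32 C8 trimethylsilyl ether
Product: 34 C11 enol triflate, via potassium enolate 33 (not isolated)
Conditions: KN(SiMe3)2, THF, −78 °C; PhNTf2, −78 °C
Reagents that add atoms: N-phenylbis(trifluoromethanesulfonimide) FC(F)(F)S(=O)(=O)N(c1ccccc1)S(=O)(=O)C(F)(F)F; potassium bis(trimethylsilyl)amide [K+].C[Si](C)(C)[N-][Si](C)(C)C (potassium in 33 only)
Why: Kinetic deprotonation of the methyl ketone at the methyl group and O-triflation of enolate 33 (enol triflate formation) should succeed because the terminal enolate cannot expel the C10 carboxylate, which only the C1 enolate could do.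

Step 22
Reactants: 34 C11 enol triflate
Product: 36 protected acrylic acid, via mixed acetic anhydride 35 (not isolated)
Conditions: Pd(OAc)2 (5 mol%), PPh3, KOAc, CO (1 atm), DMF, rt; aq. work-up
Reagents that add atoms: carbon monoxide [C-]#[O+]; potassium acetate CC(=O)[O-].[K+] (acetyl group in 35, one carboxyl oxygen in 36)
Why: Palladium-catalysed hydroxycarbonylation of an alkenyl triflate (oxidative addition to zerovalent palladium, CO insertion, capture by acetate, hydrolysis on work-up) should give the acrylic acid at room temperature, where the hindered allylic acetate is not expected to ionise.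

Step 23
Reactants: 36 protected acrylic acid
Product: 37 target CNP0468194.4
Conditions: AcOH/THF/H2O (3:1:1), rt
Reagents that add atoms: none
Why: Mild acidic hydrolysis should cleave the seven-membered acetonide and the tertiary trimethylsilyl ether while the esters, the allylic acetate and the acrylic acid persist, and the E geometry prevents lactonisation of the freed diol.

**Compound list**

1 | 2-methoxy-5-methylphenol | COc1ccc(C)cc1O | starting material
2 | (S)-but-3-en-2-ol | C[C@H](O)C=C | starting material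
3 | 6-[(2S)-but-3-en-2-yloxy]-6-methoxy-3-methylcyclohexa-2,4-dien-1-one, the ketal epimer that leads to 4 | C=C[C@H](C)O[C@]1(OC)C(=O)C=C(C)C=C1 | intermediate
4 | tricyclic keto ketal: bicyclo[2.2.2]octenone with bridges C3–C4(=O), C1–C10 and C7=C8(CH3); C3 bears OCH3 (toward the alkene bridge) and an oxolane oxygen joining it to C11 [(S), CH3] on C1 | C[C@@H]1O[C@]2(OC)C(=O)[C@@H]3C[C@H]1[C@H]2C=C3C | intermediate
5 | 8-[(1S)-1-hydroxyethyl]-6-methylbicyclo[2.2.2]oct-5-en-2-one (C4 ketone, C3 = CH2, hydroxyethyl on C1 syn to the C3–C4 bridge) | C[C@H](O)[C@@H]1[C@@H]2CC(=O)[C@H](C1)C(C)=C2 | intermediate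
6 | tert-butyldimethylsilyl ether of 5 | CC(C)(C)[Si](C)(C)O[C@@H](C)[C@@H]1[C@@H]2CC(=O)[C@H](C1)C(C)=C2 | intermediate
7 | vinylmagnesium bromide | C=C[Mg]Br | starting material
8 | C4 tertiary carbinol of 6: vinyl syn to the C7=C8 bridge, OH syn to the C1–C10 bridge | CC(C)(C)[Si](C)(C)O[C@@H](C)[C@@H]1[C@@H]2C[C@@](O)(C=C)[C@H](C1)C(C)=C2 | intermediate
9 | potassium alkoxide of 8 | CC(C)(C)[Si](C)(C)O[C@@H](C)[C@@H]1[C@@H]2C[C@@]([O-])(C=C)[C@H](C1)C(C)=C2.[K+] | intermediate
10 | potassium C4=C5 enolate of the cis-fused bicycle (H2, H7 β; C8=C9 with 8-methyl; C1 side chain α) | CC(C)(C)[Si](C)(C)O[C@@H](C)[C@@H]1[C@@H]2CC([O-])=CC[C@@H]2C(C)=CC1.[K+] | intermediate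
11 | C4 triethylsilyl enol ether (C4=C5) of the cis-fused bicycle; C8=C9; C1 α-[(1S)-1-(tert-butyldimethylsilyloxy)ethyl] | CC(C)(C)[Si](C)(C)O[C@@H](C)[C@@H]1[C@@H]2CC(O[Si](CC)(CC)CC)=CC[C@@H]2C(C)=CC1 | intermediate
12 | 4β,5β-epoxide of 11 (4-triethylsilyloxy oxirane) | CC(C)(C)[Si](C)(C)O[C@@H](C)[C@@H]1[C@@H]2C[C@@]3(O[Si](CC)(CC)CC)O[C@H]3C[C@@H]2C(C)=CC1 | intermediate
13 | C4 ketone with 5β-triethylsilyloxy group | CC(C)(C)[Si](C)(C)O[C@@H](C)[C@@H]1[C@@H]2CC(=O)[C@@H](O[Si](CC)(CC)CC)C[C@@H]2C(C)=CC1 | intermediate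
14 | lithium C3=C4 enolate of 13 | CC(C)(C)[Si](C)(C)O[C@@H](C)[C@@H]1[C@@H]2C=C([O-])[C@@H](O[Si](CC)(CC)CC)C[C@@H]2C(C)=CC1.[Li+] | intermediate
15 | C3=C4 enol triflate (triflate on C4), 5β-triethylsilyloxy | CC(C)(C)[Si](C)(C)O[C@@H](C)[C@@H]1[C@@H]2C=C(OS(=O)(=O)C(F)(F)F)[C@@H](O[Si](CC)(CC)CC)C[C@@H]2C(C)=CC1 | intermediate
16 | diene with C3=C4 (4-methyl) and C8=C9 (8-methyl), 5β-triethylsilyloxy | CC(C)(C)[Si](C)(C)O[C@@H](C)[C@@H]1[C@@H]2C=C(C)[C@@H](O[Si](CC)(CC)CC)C[C@@H]2C(C)=CC1 | intermediate
17 | 5β-alcohol of 16 | CC(C)(C)[Si](C)(C)O[C@@H](C)[C@@H]1[C@@H]2C=C(C)[C@@H](O)C[C@@H]2C(C)=CC1 | intermediate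
18 | 5β-acetate | CC(C)(C)[Si](C)(C)O[C@@H](C)[C@@H]1[C@@H]2C=C(C)[C@@H](OC(C)=O)C[C@@H]2C(C)=CC1 | intermediate
19 | ring A enone (C8=C9–C10=O), 5β-acetate | CC(C)(C)[Si](C)(C)O[C@@H](C)[C@@H]1[C@@H]2C=C(C)[C@@H](OC(C)=O)C[C@@H]2C(C)=CC1=O | intermediate
20 | C10 ketone with 8β-pinacolboryl and 8α-methyl | CC(C)(C)[Si](C)(C)O[C@@H](C)[C@@H]1[C@@H]2C=C(C)[C@@H](OC(C)=O)C[C@@H]2[C@@](C)(B3OC(C)(C)C(C)(C)O3)CC1=O | intermediate
21 | C10 ketone with 8β-hydroxy and 8α-methyl | CC(C)(C)[Si](C)(C)O[C@@H](C)[C@@H]1[C@@H]2C=C(C)[C@@H](OC(C)=O)C[C@@H]2[C@@](C)(O)CC1=O | intermediate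
22 | 8β,10α-diol, 5β-acetate, C11 tert-butyldimethylsilyl ether | CC(C)(C)[Si](C)(C)O[C@@H](C)[C@@H]1[C@@H]2C=C(C)[C@@H](OC(C)=O)C[C@@H]2[C@@](C)(O)C[C@@H]1O | intermediate
23 | but-2-yne-1,4-diol | OCC#CCO | starting material
24 | (E)-2-(tributylstannyl)but-2-ene-1,4-diol | OC/C=C(\CO)[Sn](CCCC)(CCCC)CCCC | intermediate
25 | 2,2-dimethyl-5-(tributylstannyl)-4,7-dihydro-1,3-dioxepine | CC1(C)OCC=C([Sn](CCCC)(CCCC)CCCC)CO1 | intermediate
26 | (2,2-dimethyl-4,7-dihydro-1,3-dioxepin-5-yl)lithium | [Li]C1=CCOC(C)(C)OC1 | intermediate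
27 | 2,2-dimethyl-4,7-dihydro-1,3-dioxepine-5-carboxylic acid | CC1(C)OCC=C(C(=O)O)CO1 | intermediate
28 | mixed anhydride of 27 and 2,4,6-trichlorobenzoic acid | CC1(C)OCC=C(C(=O)OC(=O)c2c(Cl)cc(Cl)cc2Cl)CO1 | intermediate
29 | 10α-(dioxepine-5-carbonyloxy) ester of 22, 8β-OH free | CC(C)(C)[Si](C)(C)O[C@@H](C)[C@@H]1[C@@H]2C=C(C)[C@@H](OC(C)=O)C[C@@H]2[C@@](C)(O)C[C@@H]1OC(=O)C1=CCOC(C)(C)OC1 | intermediate
30 | C11 (S)-alcohol of 29 | C[C@H](O)[C@@H]1[C@@H]2C=C(C)[C@@H](OC(C)=O)C[C@@H]2[C@@](C)(O)C[C@@H]1OC(=O)C1=CCOC(C)(C)OC1 | intermediate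
31 | C11 methyl ketone (1α-acetyl) | CC(=O)[C@@H]1[C@@H]2C=C(C)[C@@H](OC(C)=O)C[C@@H]2[C@@](C)(O)C[C@@H]1OC(=O)C1=CCOC(C)(C)OC1 | intermediate
32 | 8β-trimethylsilyl ether of 31 | CC(=O)[C@@H]1[C@@H]2C=C(C)[C@@H](OC(C)=O)C[C@@H]2[C@@](C)(O[Si](C)(C)C)C[C@@H]1OC(=O)C1=CCOC(C)(C)OC1 | intermediate
33 | potassium C11=C13 enolate of 32 | C=C([O-])[C@@H]1[C@@H]2C=C(C)[C@@H](OC(C)=O)C[C@@H]2[C@@](C)(O[Si](C)(C)C)C[C@@H]1OC(=O)C1=CCOC(C)(C)OC1.[K+] | intermediate
34 | C11 enol triflate (1α-[1-(triflyloxy)vinyl]) | C=C(OS(=O)(=O)C(F)(F)F)[C@@H]1[C@@H]2C=C(C)[C@@H](OC(C)=O)C[C@@H]2[C@@](C)(O[Si](C)(C)C)C[C@@H]1OC(=O)C1=CCOC(C)(C)OC1 | intermediate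
35 | mixed anhydride of acid 36 with acetic acid | C=C(C(=O)OC(C)=O)[C@@H]1[C@@H]2C=C(C)[C@@H](OC(C)=O)C[C@@H]2[C@@](C)(O[Si](C)(C)C)C[C@@H]1OC(=O)C1=CCOC(C)(C)OC1 | intermediate
36 | acrylic acid with 8β-trimethylsilyloxy group and side-chain acetonide | C=C(C(=O)O)[C@@H]1[C@@H]2C=C(C)[C@@H](OC(C)=O)C[C@@H]2[C@@](C)(O[Si](C)(C)C)C[C@@H]1OC(=O)C1=CCOC(C)(C)OC1 | intermediate
37 | CNP0468194.4: 1α-(1-carboxyvinyl), 5β-acetoxy, 8β-hydroxy-8α-methyl, 10α-[(E)-4-hydroxy-2-(hydroxymethyl)but-2-enoyloxy] cis-fused bicycle | C=C(C(=O)O)[C@@H]1[C@@H]2C=C(C)[C@@H](OC(C)=O)C[C@@H]2[C@@](C)(O)C[C@@H]1OC(=O)/C(=C/CO)CO | target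

**Step count and risks**

Total step count: 23. Longest linear sequence: 20 steps (steps 1–13 and 17–23); steps 14–16 make acid 27.

Steps most likely to fail:

Step 11. Hydrogen abstraction at the tertiary C7–H or at the ring B allylic positions may compete with attack at C10, eroding site selectivity. Fallback by oxygen transfer instead of C–H abstraction, setting out from acetate 18: mCPBA (NaHCO3, CH2Cl2, 0 °C) should epoxidise the more electron-rich C8=C9 alkene to the 8,9-epoxide F1. PhSeNa (from (PhSe)2 and NaBH4, EtOH) should open it at C9 to the hydroxy selenide F2. H2O2 then oxidises selenium and the selenoxide eliminates toward C10 to the tertiary allylic alcohol F3. Pyridinium chlorochromate (C5H5NH[CrO3Cl]) brings about the Babler–Dauben oxidative 1,3-transposition, and the sequence rejoins the route at enone 19.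

Step 12. Conjugate addition to the hindered β carbon may be slow, leaving time for base-induced epimerisation at C1 or loss of the acetate. Fallback from enone 19: nucleophilic epoxidation of the Weitz–Scheffer type (t-BuOOH, DBU, CH2Cl2) should give the 8β,9β-epoxy ketone F4, and reductive cleavage of its Cα–O bond with PhSeNa/AcOH (from (PhSe)2 and NaBH4, EtOH) should deliver β-hydroxy ketone 21, where the route continues.

Step 21. Deprotonation at C1 instead of the methyl group would be followed by β-elimination of the C10 carboxylate, and ester enolisation may compete. Fallback without an enolate, from methyl ketone 31 (before silylation): Tebbe methylenation (Cp2Ti(μ-Cl)(μ-CH2)AlMe2, pyridine, THF, −40 → 0 °C), which prefers ketones over esters, should give the isopropenyl compound F5. Allylic oxidation of its methyl group (SeO2 cat., t-BuOOH, CH2Cl2; then MnO2) should give the 2-substituted acrolein F6; here the acetoxy-flanked ring B alkene is the competing site. Pinnick oxidation (NaClO2, NaH2PO4, 2-methylbut-2-ene) should give the acrylic acid F7, and the conditions of step 23 then remove its acetonide and return to the route at target 37.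

Further compounds
F1 | step 11 | 8β,9β-epoxide of acetate 18 | CC(C)(C)[Si](C)(C)O[C@@H](C)[C@@H]1[C@@H]2C=C(C)[C@@H](OC(C)=O)C[C@@H]2[C@@]3(C)O[C@H]3C1
F2 | step 11 | 8β-hydroxy-9α-phenylselanyl compound | CC(C)(C)[Si](C)(C)O[C@@H](C)[C@@H]1[C@@H]2C=C(C)[C@@H](OC(C)=O)C[C@@H]2[C@@](C)(O)[C@H]([Se]c2ccccc2)C1
F3 | step 11 | tertiary allylic alcohol (8β-hydroxy, C9=C10) | CC(C)(C)[Si](C)(C)O[C@@H](C)[C@@H]1[C@@H]2C=C(C)[C@@H](OC(C)=O)C[C@@H]2[C@@](C)(O)C=C1
F4 | step 12 | 8β,9β-epoxy C10 ketone | CC(C)(C)[Si](C)(C)O[C@@H](C)[C@@H]1[C@@H]2C=C(C)[C@@H](OC(C)=O)C[C@@H]2[C@@]3(C)O[C@H]3C1=O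
F5 | step 21 | 1α-isopropenyl compound (8β-OH free, side-chain acetonide) | C=C(C)[C@@H]1[C@@H]2C=C(C)[C@@H](OC(C)=O)C[C@@H]2[C@@](C)(O)C[C@@H]1OC(=O)C1=CCOC(C)(C)OC1
F6 | step 21 | 1α-(1-formylvinyl) compound | C=C(C=O)[C@@H]1[C@@H]2C=C(C)[C@@H](OC(C)=O)C[C@@H]2[C@@](C)(O)C[C@@H]1OC(=O)C1=CCOC(C)(C)OC1
F7 | step 21 | acrylic acid with 8β-OH free and side-chain acetonide | C=C(C(=O)O)[C@@H]1[C@@H]2C=C(C)[C@@H](OC(C)=O)C[C@@H]2[C@@](C)(O)C[C@@H]1OC(=O)C1=CCOC(C)(C)OC1
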